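**Retrosynthetic overview** (side chain numbered C1'' = benzylic CH2, C2'' = stereocentre, up to C5'' = carbinol carbon)
- Ring B is attached at C2 by an enantioselective Hayashi–Miyaura 1,4-addition of a 2,4-bis(silyloxy)phenylboronic acid to an 8-alkyl-5-methoxy-7-silyloxychromone. Ring C comes from the acetyl group of ring A plus a one-carbon aminal ester.
- The C1''–C2'' bond is made at the aldehyde oxidation level. A 3-formylacetophenone (ring A) undergoes an enantioselective oxonium-ene annulation with the silyl ether of 2,6-dimethylhept-5-en-2-ol, which is one step from 6-methylhept-5-en-2-one.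
- Enabling feature: O–C5''–C4''–C3''–C2''–C1'' is a latent oxane, and the isopropenyl group on C2'' is the footprint of an ene reaction of a Me2C=CH unit. C8 of ring A lies between O7 and O1 and para to the 5-OMe, so a cation at C1'' is easy to make twice.
- Ionic hydrogenation of the benzylic C1''–O bond opens the temporary oxane again. It returns the CH2 group and the tertiary alcohol (as its silyl ether) in one step.
- Ring order: ring A is bought; the temporary oxane is closed in step 4 and opened in step 5; ring C is closed in step 7; ring B is attached in step 11.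

Key step: step 4

Assumption: the sense of induction of the chiral acid (step 4) and of the bisphosphine (step 11) cannot be predicted with certainty, so in each case the antipode that gives the drawn configuration is taken.

**Step 1**
Reactants: 1 1-(2,4-dihydroxy-6-methoxyphenyl)ethan-1-one
Product: 3 3-acetyl-2,6-dihydroxy-4-methoxybenzaldehyde, via aryl iminium salt 2 (not isolated)
Conditions: POCl3 (1.1 equiv), DMF, EtOAc, 0 °C to rt; then H2O, 50 °C
Reagents that add atoms: N,N-dimethylformamide CN(C)C=O; water O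
Why: Vilsmeier–Haack formylation of a phloroglucinol-type ring outruns attack on the acetyl group at this temperature, and the carbon between the two free hydroxyls (para to OMe) should react because the other free position is shielded by the methoxy methyl group that the acetyl group pushes towards it.

**Step 2**
Reactants: 3 3-acetyl-2,6-dihydroxy-4-methoxybenzaldehyde
Product: 4 3-acetyl-4-methoxy-2,6-bis(prop-2-enyloxy)benzaldehyde
Conditions: allyl bromide (3 equiv), K2CO3, DMF, 50 °C
Reagents that add atoms: allyl bromide C=CCBr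
Why: Williamson etherification of two acidic chelated phenols caps every internal oxygen nucleophile that could intercept the cation of step 4.

**Step 3**
Reactants: 5 6-methylhept-5-en-2-one
Product: 7 [(2,6-dimethylhept-5-en-2-yl)oxy]trimethylsilane, via lithium alkoxide 6 (not isolated)
Conditions: MeLi, Et2O, −78 °C; then Me3SiCl, −78 °C to rt
Reagents that add atoms: methyllithium [Li]C; chlorotrimethylsilane C[Si](C)(C)Cl
Why: 1,2-addition of methyllithium to the methyl ketone and in situ O-silylation of the lithium alkoxide give the tertiary silyl ether in one flask.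

**Step 4**
Reactants: 4 3-acetyl-4-methoxy-2,6-bis(prop-2-enyloxy)benzaldehyde; 7 [(2,6-dimethylhept-5-en-2-yl)oxy]trimethylsilane
Product: 9 1-{3-[(2R,3S)-6,6-dimethyl-3-(prop-1-en-2-yl)oxan-2-yl]-6-methoxy-2,4-bis(prop-2-enyloxy)phenyl}ethan-1-one, via oxocarbenium ion 8 (not isolated)
Conditions: BINOL-derived N-triflyl imidodiphosphorimidate Brønsted acid (5 mol %, 3,3'-aryl groups chosen by screening), CH2Cl2, −40 °C
Reagents that add atoms: none
Why: Proposed new method: the acid (or the silylium ion pair it forms with 7) activates the aldehyde of 4, the silyl ether oxygen adds and trimethylsilanol leaves to give the (E)-oxocarbenium ion 8 paired with the chiral anion, and the CH terminus of the trisubstituted alkene then attacks the C=O+ carbon while a geminal methyl group gives its proton to the anion, which creates the CH–CH bond and the isopropenyl group and frees the acid again. The closest known reaction types are the Lewis acid promoted oxonium-ene (Prins-type) cyclisation of aldehydes with 6-methylhept-5-en-2-ol to 3-isopropenyloxanes and the asymmetric Prins and carbonyl-ene cyclisations catalysed by confined chiral acids, and what is new is the tertiary silyl ether partner and the enantioselective form of this ring closure. The oxane closes 6-exo-trig at the alkene with the C=O+ unit endocyclic, through a chair in which the aryl group and the developing 2-propyl cation are both equatorial. This chair sets the 2,3-trans relation, and the chiral anion selects the alkene face and hence the (3S) centre, the only one that survives, because the (2R) centre is erased in step 5. The step needs ene-type proton loss instead of cation capture, which the allyl caps on both ortho oxygens secure, and it needs attack by the right alkene, which is secured because the trisubstituted alkene is far more nucleophilic than the allyl ethers and alone can reach a six-membered chair, while no 2-oxonia-Cope path to racemisation exists because the alkene is one carbon too far from oxygen. The para methoxy and the two ortho alkoxy groups of ring A make ion 8 accessible at low temperature, and the gem-dimethyl group favours ring closure.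

**Step 5**
Reactants: 9 the (2R,3S)-oxane of step 4
Product: 11 1-{6-methoxy-3-[(2R)-5-methyl-2-(prop-1-en-2-yl)-5-(triethylsilyloxy)hexyl]-2,4-bis(prop-2-enyloxy)phenyl}ethan-1-one, via benzylic cation 10 (not isolated)
Conditions: Et3SiH (3 equiv), Et3SiOTf (10 mol %), 2,6-di-tert-butyl-4-methylpyridine (20 mol %), CH2Cl2, −78 to −40 °C; Et3N quench
Reagents that add atoms: triethylsilane CC[SiH](CC)CC
Why: In this ionic hydrogenation, silylation of the ring oxygen triggers SN1 scission of the benzylic C–O bond only (one para and two ortho oxygen donors stabilise 10), and hydride transfer from Et3SiH passes the silyl cation on, so the CH2 group and the silyl-protected tertiary alcohol appear together while the adjacent stereocentre is untouched.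

**Step 6**
Reactants: 11 the bis(allyl) ether of step 5
Product: 12 1-{2,4-dihydroxy-6-methoxy-3-[(2R)-5-methyl-2-(prop-1-en-2-yl)-5-(triethylsilyloxy)hexyl]phenyl}ethan-1-one
Conditions: Pd(PPh3)4 (5 mol %), morpholine, THF, rt
Reagents that add atoms: none
Why: In this Tsuji–Trost-type deallylation, zerovalent palladium ionises the aryl allyl ethers and morpholine traps the allyl unit under neutral conditions that spare the alkene, the ketone and the silyl ether.

**Step 7**
Reactants: 12 the dihydroxyacetophenone of step 6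
Product: 14 7-hydroxy-5-methoxy-8-[(2R)-5-methyl-2-(prop-1-en-2-yl)-5-(triethylsilyloxy)hexyl]-4H-chromen-4-one, via enaminone 13 (not isolated)
Conditions: t-BuOCH(NMe2)2, toluene, 80 °C; then AcOH, 50 °C
Reagents that add atoms: tert-butoxybis(dimethylamino)methane CN(C)C(N(C)C)OC(C)(C)C
Why: In this enaminone route to chromones, the acetyl CH3 condenses with the aminal ester and mild acid lets the hydroxyl ortho to the acyl group add and expel dimethylamine to close ring C, and the tert-butoxy reagent avoids the O-methylation that the dimethyl acetal of DMF can cause.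

**Step 8**
Reactants: 14 the 7-hydroxychromone of step 7
Product: 15 7-(tert-butyldimethylsilyloxy)-5-methoxy-8-[(2R)-5-methyl-2-(prop-1-en-2-yl)-5-(triethylsilyloxy)hexyl]-4H-chromen-4-one
Conditions: TBSCl, imidazole, DMF, rt
Reagents that add atoms: tert-butylchlorodimethylsilane CC(C)(C)[Si](C)(C)Cl
Why: Standard silylation of the only free hydroxyl removes the acidic proton that could quench aryl-rhodium species in step 11.

**Step 9**
Reactants: 16 4-bromobenzene-1,3-diol
Product: 17 1-bromo-2,4-bis(tert-butyldimethylsilyloxy)benzene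
Conditions: TBSCl (2.3 equiv), imidazole, DMF, rt
Reagents that add atoms: tert-butylchlorodimethylsilane CC(C)(C)[Si](C)(C)Cl
Why: Standard double silylation is used because fluoride removes silyl ethers at the end without acid, base or hydrogen, each of which would endanger the alkene, the tertiary alcohol or C2.

**Step 10**
Reactants: 17 1-bromo-2,4-bis(tert-butyldimethylsilyloxy)benzene
Product: 20 [2,4-bis(tert-butyldimethylsilyloxy)phenyl]boronic acid, via aryllithium 18 (not isolated), via lithium arylborate 19 (not isolated)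
Conditions: B(OiPr)3 present from the start, n-BuLi added last, THF/toluene, −78 °C; then 1 M HCl, 0 °C
Reagents that add atoms: triisopropyl borate CC(C)OB(OC(C)C)OC(C)C; water O
Why: Bromine–lithium exchange with in situ borate quench traps the aryllithium before the ortho silyl group can migrate from oxygen to carbon, and mild hydrolysis frees the boronic acid.

**Step 11**
Reactants: 15 the 7-silyloxychromone of step 8; 20 [2,4-bis(tert-butyldimethylsilyloxy)phenyl]boronic acid
Product: 21 (2S)-2-[2,4-bis(tert-butyldimethylsilyloxy)phenyl]-7-(tert-butyldimethylsilyloxy)-5-methoxy-8-[(2R)-5-methyl-2-(prop-1-en-2-yl)-5-(triethylsilyloxy)hexyl]-2,3-dihydro-4H-chromen-4-one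
Conditions: [Rh(OH)(cod)]2 (2.5 mol %), (S)-6,6'-dimethoxy-2,2'-bis[bis(3,4,5-trifluorophenyl)phosphino]-1,1'-biphenyl, toluene/H2O, 30 °C
Reagents that add atoms: none
Why: In this Hayashi–Miyaura reaction on a chromone, the aryl-rhodium species adds 1,4, water protonates the rhodium enolate, and the chiral bisphosphine shields one face of C2 and so sets (2S) independently of the remote side-chain centre.

**Step 12**
Reactants: 21 the fully silylated flavanone of step 11
Product: 22 (2S)-2-(2,4-dihydroxyphenyl)-7-hydroxy-8-[(2R)-5-hydroxy-5-methyl-2-(prop-1-en-2-yl)hexyl]-5-methoxy-2,3-dihydro-4H-chromen-4-one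
Conditions: HF·pyridine, pyridine, THF, 0 °C to rt
Reagents that add atoms: none
Why: Fluoride cleaves the three aryl silyl ethers and the tertiary triethylsilyl ether in a buffered medium that neither protonates the isopropenyl group nor opens ring C, so both stereocentres are kept.

**Compound list**
1 | 1-(2,4-dihydroxy-6-methoxyphenyl)ethan-1-one | CC(=O)c1c(O)cc(O)cc1OC | starting material
2 | [(3-acetyl-2,6-dihydroxy-4-methoxyphenyl)methylidene]dimethylammonium dichlorophosphate | CC(=O)c1c(O)c(C=[N+](C)C)c(O)cc1OC.[O-]P(=O)(Cl)Cl | intermediate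
3 | 3-acetyl-2,6-dihydroxy-4-methoxybenzaldehyde | CC(=O)c1c(O)c(C=O)c(O)cc1OC | intermediate
4 | 3-acetyl-4-methoxy-2,6-bis(prop-2-enyloxy)benzaldehyde | CC(=O)c1c(OCC=C)c(C=O)c(OCC=C)cc1OC | intermediate
5 | 6-methylhept-5-en-2-one | CC(=O)CCC=C(C)C | starting material
6 | lithium 2,6-dimethylhept-5-en-2-olate | [Li+].CC(C)=CCCC(C)(C)[O-] | intermediate
7 | [(2,6-dimethylhept-5-en-2-yl)oxy]trimethylsilane | CC(C)=CCCC(C)(C)O[Si](C)(C)C | intermediate
8 | (E)-[3-acetyl-4-methoxy-2,6-bis(prop-2-enyloxy)benzylidene](2,6-dimethylhept-5-en-2-yl)oxonium, paired with the catalyst anion | CC(C)=CCCC(C)(C)/[O+]=C/c1c(OCC=C)cc(OC)c(C(C)=O)c1OCC=C | intermediate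
9 | 1-{3-[(2R,3S)-6,6-dimethyl-3-(prop-1-en-2-yl)oxan-2-yl]-6-methoxy-2,4-bis(prop-2-enyloxy)phenyl}ethan-1-one | C=C(C)[C@@H]1CCC(C)(C)O[C@H]1c1c(OCC=C)cc(OC)c(C(C)=O)c1OCC=C | intermediate
10 | ring-opened benzylic cation bearing the triethylsilyl ether (adjacent centre unchanged) | C=C(C)[C@H](CCC(C)(C)O[Si](CC)(CC)CC)[CH+]c1c(OCC=C)cc(OC)c(C(C)=O)c1OCC=C | intermediate
11 | 1-{6-methoxy-3-[(2R)-5-methyl-2-(prop-1-en-2-yl)-5-(triethylsilyloxy)hexyl]-2,4-bis(prop-2-enyloxy)phenyl}ethan-1-one | C=C(C)[C@H](CCC(C)(C)O[Si](CC)(CC)CC)Cc1c(OCC=C)cc(OC)c(C(C)=O)c1OCC=C | intermediate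
12 | 1-{2,4-dihydroxy-6-methoxy-3-[(2R)-5-methyl-2-(prop-1-en-2-yl)-5-(triethylsilyloxy)hexyl]phenyl}ethan-1-one | C=C(C)[C@H](CCC(C)(C)O[Si](CC)(CC)CC)Cc1c(O)cc(OC)c(C(C)=O)c1O | intermediate
13 | (E)-3-(dimethylamino)-1-{2,4-dihydroxy-6-methoxy-3-[(2R)-5-methyl-2-(prop-1-en-2-yl)-5-(triethylsilyloxy)hexyl]phenyl}prop-2-en-1-one | C=C(C)[C@H](CCC(C)(C)O[Si](CC)(CC)CC)Cc1c(O)cc(OC)c(C(=O)/C=C/N(C)C)c1O | intermediate
14 | 7-hydroxy-5-methoxy-8-[(2R)-5-methyl-2-(prop-1-en-2-yl)-5-(triethylsilyloxy)hexyl]-4H-chromen-4-one | C=C(C)[C@H](CCC(C)(C)O[Si](CC)(CC)CC)Cc1c(O)cc(OC)c2c1OC=CC2=O | intermediate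
15 | 7-(tert-butyldimethylsilyloxy)-5-methoxy-8-[(2R)-5-methyl-2-(prop-1-en-2-yl)-5-(triethylsilyloxy)hexyl]-4H-chromen-4-one | C=C(C)[C@H](CCC(C)(C)O[Si](CC)(CC)CC)Cc1c(O[Si](C)(C)C(C)(C)C)cc(OC)c2c1OC=CC2=O | intermediate
16 | 4-bromobenzene-1,3-diol | Oc1ccc(Br)c(O)c1 | starting material
17 | 1-bromo-2,4-bis(tert-butyldimethylsilyloxy)benzene | CC(C)(C)[Si](C)(C)Oc1ccc(Br)c(O[Si](C)(C)C(C)(C)C)c1 | intermediate
18 | [2,4-bis(tert-butyldimethylsilyloxy)phenyl]lithium | [Li]c1ccc(O[Si](C)(C)C(C)(C)C)cc1O[Si](C)(C)C(C)(C)C | intermediate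
19 | lithium [2,4-bis(tert-butyldimethylsilyloxy)phenyl]triisopropoxyborate | [Li+].CC(C)O[B-](OC(C)C)(OC(C)C)c1ccc(O[Si](C)(C)C(C)(C)C)cc1O[Si](C)(C)C(C)(C)C | intermediate
20 | [2,4-bis(tert-butyldimethylsilyloxy)phenyl]boronic acid | OB(O)c1ccc(O[Si](C)(C)C(C)(C)C)cc1O[Si](C)(C)C(C)(C)C | intermediate
21 | (2S)-2-[2,4-bis(tert-butyldimethylsilyloxy)phenyl]-7-(tert-butyldimethylsilyloxy)-5-methoxy-8-[(2R)-5-methyl-2-(prop-1-en-2-yl)-5-(triethylsilyloxy)hexyl]-2,3-dihydro-4H-chromen-4-one | C=C(C)[C@H](CCC(C)(C)O[Si](CC)(CC)CC)Cc1c(O[Si](C)(C)C(C)(C)C)cc(OC)c2c1O[C@H](c1ccc(O[Si](C)(C)C(C)(C)C)cc1O[Si](C)(C)C(C)(C)C)CC2=O | intermediate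
22 | (2S)-2-(2,4-dihydroxyphenyl)-7-hydroxy-8-[(2R)-5-hydroxy-5-methyl-2-(prop-1-en-2-yl)hexyl]-5-methoxy-2,3-dihydro-4H-chromen-4-one | C=C(C)[C@H](CCC(C)(C)O)Cc1c(O)cc(OC)c2c1O[C@H](c1ccc(O)cc1O)CC2=O | target

Total step count: 12. Longest linear sequence: 9 steps (1, 2, 4, 5, 6, 7, 8, 11, 12).

**Steps most likely to fail**

**Step 4.**
- Possible failures: poor facial discrimination by the chiral anion towards a doubly ortho-substituted aryl oxocarbenium ion, slow build-up of the hindered tertiary oxocarbenium ion, or ionisation of the tertiary C–O bond of the silyl ether.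
- Fallback: catalyst control is replaced by a stereogenic tether, using the known diastereoselective oxonium-ene cyclisation. It sets out from 4 and returns at 11.
- Aldehyde 4 is condensed with commercial (R)-6-methylhept-5-en-2-ol under In(OTf)3 in CH2Cl2. A chair with aryl, isopropenyl and 6-methyl all equatorial should give the (2R,3S,6R)-6-methyloxane F1.
- Et3SiH/Et3SiOTf opens it to the secondary triethylsilyl ether F2, and PPTS in MeOH frees the secondary alcohol F3.
- Dess–Martin periodinane gives the aliphatic methyl ketone F4.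
- MeTi(OiPr)3 adds to the unhindered aliphatic ketone and leaves the doubly ortho-substituted aryl ketone alone, giving the tertiary alcohol F5.
- Et3SiOTf/2,6-lutidine then comes back to the route at 11.

**Step 11.**
- Possible failures: slow transmetallation and insertion of the ortho-silyloxy aryl group, protodeboronation, or a second 1,2-addition to the product ketone.
- Fallback: ring C is closed by oxa-Michael addition instead of C–C bond formation. It sets out from 11 and returns at 22.
- 2,4-Dihydroxybenzaldehyde, allyl bromide and K2CO3 give 2,4-bis(prop-2-enyloxy)benzaldehyde F6.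
- Claisen–Schmidt condensation of F6 with 11 (KOH, EtOH) gives the tetraallyl chalcone F7, and Pd(PPh3)4/morpholine gives the tetrahydroxychalcone F8.
- NaOAc in refluxing EtOH closes ring C without facial control. Because C2'' is fixed, the two C2 epimers are diastereomers.
- The (2S)-flavanone F9 is separated by chromatography. The (2R)-flavanone F10 is re-equilibrated under the same conditions and recycled.
- HF·pyridine on F9 comes back to the route at 22.

**Step 5.**
- Possible failures: protonation of the isopropenyl group by adventitious acid, loss of the C2'' proton from the benzylic cation with erosion of the stereocentre, or hydrosilylation of the acetyl group.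
- Fallback: the cationic manifold is exchanged for a neutral ortho-quinone methide manifold. It sets out from 9 and returns at 12.
- Pd(PPh3)4/morpholine on 9 gives the dihydroxyaryl oxane F11.
- With catalytic diphenyl phosphate and a Hantzsch ester in toluene, the ortho-hydroxybenzyl ether opens reversibly to the ortho-quinone methide F12. This is reduced irreversibly (known transfer hydrogenation of such methides) to the triol F13.
- Et3SiOTf/2,6-lutidine gives the tris(triethylsilyl) ether F14.
- Brief K2CO3/MeOH cleaves only the two aryl silyl ethers and comes back to the route at 12.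

**Further compounds**
F1 | step 4 | 1-{6-methoxy-3-[(2R,3S,6R)-6-methyl-3-(prop-1-en-2-yl)oxan-2-yl]-2,4-bis(prop-2-enyloxy)phenyl}ethan-1-one | C=C(C)[C@@H]1CC[C@@H](C)O[C@H]1c1c(OCC=C)cc(OC)c(C(C)=O)c1OCC=C
F2 | step 4 | 1-{6-methoxy-3-[(2R,5R)-2-(prop-1-en-2-yl)-5-(triethylsilyloxy)hexyl]-2,4-bis(prop-2-enyloxy)phenyl}ethan-1-one | C=C(C)[C@H](CC[C@@H](C)O[Si](CC)(CC)CC)Cc1c(OCC=C)cc(OC)c(C(C)=O)c1OCC=C
F3 | step 4 | 1-{3-[(2R,5R)-5-hydroxy-2-(prop-1-en-2-yl)hexyl]-6-methoxy-2,4-bis(prop-2-enyloxy)phenyl}ethan-1-one | C=C(C)[C@H](CC[C@@H](C)O)Cc1c(OCC=C)cc(OC)c(C(C)=O)c1OCC=C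
F4 | step 4 | (5R)-5-{[3-acetyl-4-methoxy-2,6-bis(prop-2-enyloxy)phenyl]methyl}-6-methylhept-6-en-2-one | C=C(C)[C@H](CCC(C)=O)Cc1c(OCC=C)cc(OC)c(C(C)=O)c1OCC=C
F5 | step 4 | 1-{3-[(2R)-5-hydroxy-5-methyl-2-(prop-1-en-2-yl)hexyl]-6-methoxy-2,4-bis(prop-2-enyloxy)phenyl}ethan-1-one | C=C(C)[C@H](CCC(C)(C)O)Cc1c(OCC=C)cc(OC)c(C(C)=O)c1OCC=C
F6 | step 11 | 2,4-bis(prop-2-enyloxy)benzaldehyde | O=Cc1ccc(OCC=C)cc1OCC=C
F7 | step 11 | (E)-tetraallyl chalcone from 11 and F6 | C=C(C)[C@H](CCC(C)(C)O[Si](CC)(CC)CC)Cc1c(OCC=C)cc(OC)c(C(=O)/C=C/c2ccc(OCC=C)cc2OCC=C)c1OCC=C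
F8 | step 11 | (E)-tetrahydroxychalcone triethylsilyl ether | C=C(C)[C@H](CCC(C)(C)O[Si](CC)(CC)CC)Cc1c(O)cc(OC)c(C(=O)/C=C/c2ccc(O)cc2O)c1O
F9 | step 11 | (2S)-flavanone with free phenols and tertiary triethylsilyl ether | C=C(C)[C@H](CCC(C)(C)O[Si](CC)(CC)CC)Cc1c(O)cc(OC)c2c1O[C@H](c1ccc(O)cc1O)CC2=O
F10 | step 11 | (2R)-flavanone epimer of F9 | C=C(C)[C@H](CCC(C)(C)O[Si](CC)(CC)CC)Cc1c(O)cc(OC)c2c1O[C@@H](c1ccc(O)cc1O)CC2=O
F11 | step 5 | 1-{3-[(2R,3S)-6,6-dimethyl-3-(prop-1-en-2-yl)oxan-2-yl]-2,4-dihydroxy-6-methoxyphenyl}ethan-1-one | C=C(C)[C@@H]1CCC(C)(C)O[C@H]1c1c(O)cc(OC)c(C(C)=O)c1O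
F12 | step 5 | ortho-quinone methide from ring opening of F11 | C=C(C)[C@H](CCC(C)(C)O)C=C1C(=O)C=C(OC)C(C(C)=O)=C1O
F13 | step 5 | 1-{2,4-dihydroxy-3-[(2R)-5-hydroxy-5-methyl-2-(prop-1-en-2-yl)hexyl]-6-methoxyphenyl}ethan-1-one | C=C(C)[C@H](CCC(C)(C)O)Cc1c(O)cc(OC)c(C(C)=O)c1O
F14 | step 5 | tris(triethylsilyl) ether of F13 | C=C(C)[C@H](CCC(C)(C)O[Si](CC)(CC)CC)Cc1c(O[Si](CC)(CC)CC)cc(OC)c(C(C)=O)c1O[Si](CC)(CC)CC
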